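Numbering used throughout (cladiellane): cyclohexane = C1, C10–C14 (O on C11, Me on C12); tetrahydrofuran = C1, C2, O, C9, C10; oxonene = C2–C9 plus O; oxepane = C1, C2, C3, O, C16, C15, C14.
Retrosynthetic cuts, in order: O–C16 (oxepane), the C11 ester, C6=C7 (oxonene), C8–C9, then the C10–C1 ring bond together with the C9–O bond of a lactone.
Enabling feature: ring-fusion carbon C10 carries the exocyclic ring carbon C9, and C1 carries C2 whose oxygen is 1,4 to C9. A cycloheptanone with C9 as the ring carbonyl between C10 and C1 can therefore extrude C9 by Wolff rearrangement (C1 migrates to C10), and the C2 hydroxyl captures the ketene, so the seven-membered ring becomes the cyclohexane and the oxygen ring closes as a lactone in one operation.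
Forward order: meso furan/oxyallyl [4+3] adduct → enantioselective ring opening to a cycloheptene → conjugate addition and aldol → diazo transfer → ring contraction with lactonisation (cyclohexane + oxygen ring) → allylation and reduction at C9 → ring-closing metathesis (oxonene) → butyrate → hydroboration → oxepane.
Stereochemistry: C11/C12 from the catalyst-controlled syn ring opening; C14 by 1,3-induction, C1 trans to C14, C2 by a syn-selective aldol; C3 from (R)-2-methylglycidol; C10 by protonation of the lactone enol; C9 by convex-face hydride delivery; C15 by A(1,3)-controlled hydroboration; the Z alkene by ring size.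

Key step: step 12

Remark: 8-oxabicyclo[3.2.1]oct-6-en-3-one (the furan/oxyallyl cation [4+3] cycloadduct) is taken as a purchasable compound.

Step 1
Reactants: 1 (R)-2-methylglycidol; 2 allylmagnesium chloride
Product: 3 (S)-2-methylhex-5-ene-1,2-diol
Conditions: allylMgCl (2.2 equiv), CuI (10 mol %), THF, −30 to 0 °C; aq. NH4Cl
Reagents that add atoms: allylmagnesium chloride, C=CC[Mg]Cl
Why: Copper-catalysed Grignard opening of the epoxide (SN2 at its unsubstituted carbon) leaves the quaternary centre untouched, so the (R)-epoxide should give the (S)-diol that becomes C3 of the target.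

Step 2
Reactants: 3; 4 tert-butyldimethylsilyl triflate
Product: 5 (S)-1,2-bis(tert-butyldimethylsilyloxy)-2-methylhex-5-ene
Conditions: TBSOTf (2.5 equiv), 2,6-lutidine, CH2Cl2, 0 °C to rt
Reagents that add atoms: tert-butyldimethylsilyl triflate, CC(C)(C)[Si](C)(C)OS(=O)(=O)C(F)(F)F
Why: Silylation with a silyl triflate is forceful enough for the tertiary hydroxyl, so both hydroxyls are protected without touching the stereocentre.

Step 3
Reactants: 5
Product: 6 (S)-2-(tert-butyldimethylsilyloxy)-2-methylhex-5-en-1-ol
Conditions: HF·pyridine, pyridine, THF, 0 °C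
Reagents that add atoms: none
Why: Selective desilylation, because the unhindered primary silyl ether is cleaved far faster than the tertiary one.

Step 4
Reactants: 6
Product: 7 (S)-2-(tert-butyldimethylsilyloxy)-2-methylhex-5-enal (fragment 1)
Conditions: Dess–Martin periodinane, CH2Cl2, rt
Reagents that add atoms: none
Why: Dess–Martin oxidation of the primary alcohol; the α-carbon is quaternary, so the aldehyde can neither enolise nor epimerise.

Step 5
Reactants: 8 8-oxabicyclo[3.2.1]oct-6-en-3-one; 9 ethylene glycol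
Product: 10 ethylene ketal of 8 (meso spiro-dioxolane)
Conditions: HOCH2CH2OH, TsOH·H2O (cat.), benzene, reflux, Dean–Stark
Reagents that add atoms: ethylene glycol, OCCO
Why: Acid-catalysed ketalisation masks the ketone and its acidic α-hydrogens for the organozinc step; the product stays meso.

Step 6
Reactants: 10; 11 dimethylzinc
Product: 12 (7S,8R)-8-methyl-1,4-dioxaspiro[4.6]undec-9-en-7-ol
Conditions: Me2Zn, PdCl2(MeCN)2 (5 mol %), (R)-Tol-BINAP (5 mol %), Zn(OTf)2 (10 mol %), ClCH2CH2Cl, 80 °C; aq. NH4Cl
Reagents that add atoms: dimethylzinc, C[Zn]C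
Why: Palladium-catalysed enantioselective alkylative ring opening of the meso oxabicyclic alkene: syn carbopalladation on the exo face and β-oxygen elimination place the methyl group cis to the freed hydroxyl, and the chiral bisphosphine selects one enantiotopic alkene carbon, setting C11 and C12 (the ligand antipode is used if the sense of induction proves opposite).

Step 7
Reactants: 12; 13 tert-butyldimethylsilyl chloride
Product: 14 tert-butyldimethylsilyl ether of 12
Conditions: TBSCl, imidazole, DMF, rt
Reagents that add atoms: tert-butyldimethylsilyl chloride, CC(C)(C)[Si](C)(C)Cl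
Why: Standard silylation of the secondary alcohol gives a C11 protecting group that survives organometallics, base and mild Lewis acid.

Step 8
Reactants: 14; 15 water
Product: 17 (5R,6S)-6-(tert-butyldimethylsilyloxy)-5-methylcyclohept-2-en-1-one, via deconjugated enone 16 (not isolated)
Conditions: PPTS, acetone–H2O, 60 °C; then DBU (cat.), CH2Cl2, rt
Reagents that add atoms: water, O
Why: Acetal hydrolysis followed by base-mediated double-bond migration into conjugation through the dienolate (thermodynamic control; deconjugated enone that remains is separated and resubmitted), with C12 not involved.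

Step 9
Reactants: 17; 18 isopropenylmagnesium bromide; 19 chlorotrimethylsilane
Product: 20 tert-butyl{[(1S,2R,4R)-2-methyl-4-(prop-1-en-2-yl)-6-(trimethylsilyloxy)cyclohept-5-en-1-yl]oxy}dimethylsilane
Conditions: isopropenylMgBr, CuBr·SMe2 (10 mol %), Me3SiCl, HMPA, THF, −78 °C; then Et3N
Reagents that add atoms: isopropenylmagnesium bromide, C=C(C)[Mg]Br; chlorotrimethylsilane, C[Si](C)(C)Cl
Why: Copper-catalysed conjugate addition with silyl chloride trapping gives the C9–C1 enol silane regiospecifically, and the nucleophile is expected to reach C14 from the face opposite the cis-disposed C12 methyl and C11 silyloxy groups (1,3-induction).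

Step 10
Reactants: 20; 7
Product: 21 (2R,3R,5R,6S)-6-(tert-butyldimethylsilyloxy)-2-[(1R,2S)-2-(tert-butyldimethylsilyloxy)-2-methyl-1-(trimethylsilyloxy)hex-5-en-1-yl]-5-methyl-3-(prop-1-en-2-yl)cycloheptan-1-one
Conditions: TASF [(Me2N)3S][Me3SiF2] (10 mol %), THF, −78 °C
Reagents that add atoms: none
Why: Fluoride-catalysed aldol addition of the enol silane (open transition state) is syn-selective whatever the enolate geometry, and the aldehyde approaches C1 anti to the neighbouring isopropenyl group, so C1 (trans to C14) and C2 (syn aldol) are set while C3 arrives with fragment 1; silyl transfer gives the aldol as its TMS ether.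

Step 11
Reactants: 21; 22 4-acetamidobenzenesulfonyl azide
Product: 25 (3R,4R,6R,7R)-3-(tert-butyldimethylsilyloxy)-7-[(1R,2S)-2-(tert-butyldimethylsilyloxy)-1-hydroxy-2-methylhex-5-en-1-yl]-2-diazo-4-methyl-6-(prop-1-en-2-yl)cycloheptan-1-one, via trifluoroacetyl ketone 23 (not isolated), via O-TMS diazo ketone 24 (not isolated)
Conditions: LiN(SiMe3)2, THF, −78 °C; CF3CO2CH2CF3; aq. HCl work-up; then 22, Et3N, H2O, MeCN, rt; then citric acid, MeOH, 0 °C
Reagents that add atoms: 4-acetamidobenzenesulfonyl azide, CC(=O)Nc1ccc(cc1)S(=O)(=O)N=[N+]=[N-]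
Why: Detrifluoroacetylative diazo transfer (a Regitz-type reaction): kinetic deprotonation at the only α-methylene (C10), C-trifluoroacetylation, then sulfonyl azide and amine transfer the diazo group with loss of the activating group; mild acid methanolysis removes only the TMS ether.

Step 12
Reactants: 25
Product: 27 (3R,3aS,4R,6R,7R,7aS)-7-(tert-butyldimethylsilyloxy)-3-[(2S)-2-(tert-butyldimethylsilyloxy)hex-5-en-2-yl]-6-methyl-4-(prop-1-en-2-yl)hexahydro-2-benzofuran-1(3H)-one (cis-fused lactone), via ketene 26 (not isolated)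
Conditions: hν (365 nm), THF, rt
Reagents that add atoms: none
Why: Irradiation expels N2 from the cyclic 2-diazo ketone, whose diazo and carbonyl groups are locked s-cis, and C1 migrates from C9 to C10 in a concerted Wolff rearrangement, so the cycloheptanone contracts to a cyclohexylidene ketene (C10=C9=O) with C9 now exocyclic. The closest known reaction type is the photochemical Wolff ring contraction of cyclic 2-diazo ketones with capture of the ketene by an alcohol, here the internal C2 hydroxyl. The cyclohexane arises by the 1,2-shift (ring contraction, seven to six) and the lactone by addition of the C2 hydroxyl to the ketene carbon C9, a five-membered closure (5-exo-dig at the C=O bond). C1 migrates with retention, and the new centre C10 is set when the lactone enol is protonated on the face opposite the C11 silyloxy and C12 methyl groups, giving the cis ring fusion (H10 cis to H1). Only C1 can migrate, so the selectivity needed is rearrangement over carbene O–H insertion or 1,2-hydride shift, which the s-cis geometry and direct photolysis without a metal favour, and capture by the one free hydroxyl, all other oxygens being silylated.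

Step 13
Reactants: 27; 28 2-methylallylmagnesium chloride
Product: 29 hemiketal from addition of the 2-methylallyl group to C9 of 27 (C9 epimers)
Conditions: 2-methylallylMgCl, CeCl3, THF, −78 °C; aq. NH4Cl
Reagents that add atoms: 2-methylallylmagnesium chloride, C=C(C)C[Mg]Cl
Why: Organocerium addition to the γ-lactone stops at the cyclic hemiketal alkoxide, and the weakly basic reagent avoids enolisation at C10; the C9 mixture is removed in step 14.

Step 14
Reactants: 29
Product: 30 (1R,3R,3aS,4R,6R,7R,7aR)-7-(tert-butyldimethylsilyloxy)-3-[(2S)-2-(tert-butyldimethylsilyloxy)hex-5-en-2-yl]-6-methyl-1-(2-methylallyl)-4-(prop-1-en-2-yl)octahydro-2-benzofuran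
Conditions: Et3SiH, BF3·OEt2, CH2Cl2, −78 °C
Reagents that add atoms: none
Why: Reductive etherification: the Lewis acid ionises the hemiketal to the bicyclic oxocarbenium ion, and the silane delivers hydride to its convex face (the face of H10 and H1, away from the cyclohexane ring and the C2 side chain), so H9 ends cis to H10 and the 2-methylallyl group on the concave face.

Step 15
Reactants: 30
Product: 31 tricyclic oxonene with Z-C6=C7, TBS ethers on C11 and C3, isopropenyl on C14 (all stereocentres as in the target)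
Conditions: second-generation Grubbs catalyst RuCl2(=CHPh)(PCy3)(H2IMes) (10 mol %), CH2Cl2 (2 mM), 40 °C
Reagents that add atoms: none
Why: Ring-closing metathesis: the alkylidene formed at the monosubstituted alkene closes onto the 2-methylallyl group held close on the same face of the cis-2,5-disubstituted oxygen ring, whereas the α-branched isopropenyl group is the slower partner and would give a strained carbocycle; the nine-membered ring enforces the Z alkene.

Step 16
Reactants: 31
Product: 32 tricyclic C11,C3-diol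
Conditions: Bu4NF, THF, 60 °C; aq. NH4Cl
Reagents that add atoms: none
Why: Fluoride desilylation of both ethers under basic conditions, which avoids acid-triggered transannular etherification of the C3 alcohol onto C6=C7.

Step 17
Reactants: 32; 33 butyric anhydride
Product: 34 C11 butyrate of 32 (C3 hydroxyl free)
Conditions: (n-PrCO)2O, Et3N, DMAP (cat.), CH2Cl2, 0 °C to rt
Reagents that add atoms: butyric anhydride, CCCC(=O)OC(=O)CCC
Why: Nucleophile-catalysed acylation discriminates the secondary C11 hydroxyl from the tertiary C3 hydroxyl.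

Step 18
Reactants: 34; 35 hydrogen peroxide
Product: 37 C16 primary alcohol with (15R) configuration, via B-alkyl-9-BBN 36 (not isolated)
Conditions: 9-BBN, THF, 0 °C to rt; then H2O2, aq. NaOAc, 0 °C
Reagents that add atoms: hydrogen peroxide, OO
Why: Hydroboration–oxidation: 9-BBN adds to the 1,1-disubstituted alkene much faster than to the trisubstituted ring alkene and should attack the A(1,3)-minimised rotamer (H14 eclipsing C15=C16) from the C13 side, away from C1 and its C2 substituent, which sets C15 as (R).

Step 19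
Reactants: 37
Product: 39 target CNP0209450.4, via primary triflate 38 (not isolated)
Conditions: Tf2O, 2,6-lutidine, CH2Cl2, −78 °C to rt
Reagents that add atoms: none
Why: Selective triflation of the primary alcohol and intramolecular Williamson etherification (7-exo-tet) by the tertiary C3 hydroxyl held on the same face close the oxepane without touching a stereocentre.

Compound list
1 | (R)-2-methylglycidol | OC[C@]1(C)CO1 | starting material
2 | allylmagnesium chloride | C=CC[Mg]Cl | starting material
3 | (S)-2-methylhex-5-ene-1,2-diol | OC[C@@](C)(O)CCC=C | intermediate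
4 | tert-butyldimethylsilyl triflate | CC(C)(C)[Si](C)(C)OS(=O)(=O)C(F)(F)F | starting material
5 | (S)-1,2-bis(tert-butyldimethylsilyloxy)-2-methylhex-5-ene | CC(C)(C)[Si](C)(C)OC[C@@](C)(O[Si](C)(C)C(C)(C)C)CCC=C | intermediate
6 | (S)-2-(tert-butyldimethylsilyloxy)-2-methylhex-5-en-1-ol | OC[C@@](C)(O[Si](C)(C)C(C)(C)C)CCC=C | intermediate
7 | (S)-2-(tert-butyldimethylsilyloxy)-2-methylhex-5-enal (fragment 1) | O=C[C@@](C)(O[Si](C)(C)C(C)(C)C)CCC=C | intermediate
8 | 8-oxabicyclo[3.2.1]oct-6-en-3-one (meso) | O=C1C[C@H]2C=C[C@@H](C1)O2 | starting material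
9 | ethylene glycol | OCCO | starting material
10 | ethylene ketal of 8 (meso) | C1COC2(O1)C[C@H]3C=C[C@@H](C2)O3 | intermediate
11 | dimethylzinc | C[Zn]C | starting material
12 | (7S,8R)-8-methyl-1,4-dioxaspiro[4.6]undec-9-en-7-ol | O1CCOC12C[C@H](O)[C@H](C)C=CC2 | intermediate
13 | tert-butyldimethylsilyl chloride | CC(C)(C)[Si](C)(C)Cl | starting material
14 | tert-butyl{[(7S,8R)-8-methyl-1,4-dioxaspiro[4.6]undec-9-en-7-yl]oxy}dimethylsilane | O1CCOC12C[C@H](O[Si](C)(C)C(C)(C)C)[C@H](C)C=CC2 | intermediate
15 | water | O | starting material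
16 | (5R,6S)-6-(tert-butyldimethylsilyloxy)-5-methylcyclohept-3-en-1-one | O=C1C[C@H](O[Si](C)(C)C(C)(C)C)[C@H](C)C=CC1 | intermediate
17 | (5R,6S)-6-(tert-butyldimethylsilyloxy)-5-methylcyclohept-2-en-1-one | O=C1C[C@H](O[Si](C)(C)C(C)(C)C)[C@H](C)CC=C1 | intermediate
18 | isopropenylmagnesium bromide | C=C(C)[Mg]Br | starting material
19 | chlorotrimethylsilane | C[Si](C)(C)Cl | starting material
20 | tert-butyl{[(1S,2R,4R)-2-methyl-4-(prop-1-en-2-yl)-6-(trimethylsilyloxy)cyclohept-5-en-1-yl]oxy}dimethylsilane | C[Si](C)(C)OC1=C[C@H](C(C)=C)C[C@@H](C)[C@@H](O[Si](C)(C)C(C)(C)C)C1 | intermediate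
21 | (2R,3R,5R,6S)-6-(tert-butyldimethylsilyloxy)-2-[(1R,2S)-2-(tert-butyldimethylsilyloxy)-2-methyl-1-(trimethylsilyloxy)hex-5-en-1-yl]-5-methyl-3-(prop-1-en-2-yl)cycloheptan-1-one | O=C1C[C@H](O[Si](C)(C)C(C)(C)C)[C@H](C)C[C@@H](C(C)=C)[C@@H]1[C@@H](O[Si](C)(C)C)[C@@](C)(O[Si](C)(C)C(C)(C)C)CCC=C | intermediate
22 | 4-acetamidobenzenesulfonyl azide | CC(=O)Nc1ccc(cc1)S(=O)(=O)N=[N+]=[N-] | starting material
23 | C10-trifluoroacetyl derivative of 21 (chelated enol form) | O=C1/C(=C(\O)C(F)(F)F)[C@H](O[Si](C)(C)C(C)(C)C)[C@H](C)C[C@@H](C(C)=C)[C@@H]1[C@@H](O[Si](C)(C)C)[C@@](C)(O[Si](C)(C)C(C)(C)C)CCC=C | intermediate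
24 | O-TMS ether of diazo ketone 25 | O=C1C(=[N+]=[N-])[C@H](O[Si](C)(C)C(C)(C)C)[C@H](C)C[C@@H](C(C)=C)[C@@H]1[C@@H](O[Si](C)(C)C)[C@@](C)(O[Si](C)(C)C(C)(C)C)CCC=C | intermediate
25 | (3R,4R,6R,7R)-3-(tert-butyldimethylsilyloxy)-7-[(1R,2S)-2-(tert-butyldimethylsilyloxy)-1-hydroxy-2-methylhex-5-en-1-yl]-2-diazo-4-methyl-6-(prop-1-en-2-yl)cycloheptan-1-one | O=C1C(=[N+]=[N-])[C@H](O[Si](C)(C)C(C)(C)C)[C@H](C)C[C@@H](C(C)=C)[C@@H]1[C@@H](O)[C@@](C)(O[Si](C)(C)C(C)(C)C)CCC=C | intermediate
26 | ring-contracted cyclohexylidene ketene (C10=C9=O) with free C2 hydroxyl | O=C=C1[C@H](O[Si](C)(C)C(C)(C)C)[C@H](C)C[C@@H](C(C)=C)[C@@H]1[C@@H](O)[C@@](C)(O[Si](C)(C)C(C)(C)C)CCC=C | intermediate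
27 | (3R,3aS,4R,6R,7R,7aS)-7-(tert-butyldimethylsilyloxy)-3-[(2S)-2-(tert-butyldimethylsilyloxy)hex-5-en-2-yl]-6-methyl-4-(prop-1-en-2-yl)hexahydro-2-benzofuran-1(3H)-one | O=C1O[C@@H]([C@@](C)(O[Si](C)(C)C(C)(C)C)CCC=C)[C@@H]2[C@H]1[C@H](O[Si](C)(C)C(C)(C)C)[C@H](C)C[C@H]2C(C)=C | intermediate
28 | 2-methylallylmagnesium chloride | C=C(C)C[Mg]Cl | starting material
29 | C9 hemiketal of 27 bearing the 2-methylallyl group (C9 epimers) | OC1(CC(C)=C)O[C@@H]([C@@](C)(O[Si](C)(C)C(C)(C)C)CCC=C)[C@@H]2[C@H]1[C@H](O[Si](C)(C)C(C)(C)C)[C@H](C)C[C@H]2C(C)=C | intermediate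
30 | (1R,3R,3aS,4R,6R,7R,7aR)-7-(tert-butyldimethylsilyloxy)-3-[(2S)-2-(tert-butyldimethylsilyloxy)hex-5-en-2-yl]-6-methyl-1-(2-methylallyl)-4-(prop-1-en-2-yl)octahydro-2-benzofuran | C=C(C)C[C@H]1O[C@@H]([C@@](C)(O[Si](C)(C)C(C)(C)C)CCC=C)[C@@H]2[C@H]1[C@H](O[Si](C)(C)C(C)(C)C)[C@H](C)C[C@H]2C(C)=C | intermediate
31 | tricyclic Z-oxonene, C11 and C3 TBS ethers, C14 isopropenyl (stereocentres as in the target) | CC(C)(C)[Si](C)(C)O[C@H]1[C@@H]2[C@H]([C@@H](C[C@H]1C)C(C)=C)[C@H]3O[C@@H]2C/C(C)=C\CC[C@]3(C)O[Si](C)(C)C(C)(C)C | intermediate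
32 | tricyclic C11,C3-diol | O[C@H]1[C@@H]2[C@H]([C@@H](C[C@H]1C)C(C)=C)[C@H]3O[C@@H]2C/C(C)=C\CC[C@]3(C)O | intermediate
33 | butyric anhydride | CCCC(=O)OC(=O)CCC | starting material
34 | C11 butyrate of 32 | CCCC(=O)O[C@H]1[C@@H]2[C@H]([C@@H](C[C@H]1C)C(C)=C)[C@H]3O[C@@H]2C/C(C)=C\CC[C@]3(C)O | intermediate
35 | hydrogen peroxide | OO | starting material
36 | B-(C16-alkyl)-9-borabicyclo[3.3.1]nonane adduct of 34 | CCCC(=O)O[C@H]1[C@@H]2[C@H]([C@@H](C[C@H]1C)[C@@H](C)CB4C5CCCC4CCC5)[C@H]3O[C@@H]2C/C(C)=C\CC[C@]3(C)O | intermediate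
37 | (15R) C16 primary alcohol, C3 tertiary alcohol, C11 butyrate | CCCC(=O)O[C@H]1[C@@H]2[C@H]([C@@H](C[C@H]1C)[C@@H](C)CO)[C@H]3O[C@@H]2C/C(C)=C\CC[C@]3(C)O | intermediate
38 | C16 triflate of 37 | CCCC(=O)O[C@H]1[C@@H]2[C@H]([C@@H](C[C@H]1C)[C@@H](C)COS(=O)(=O)C(F)(F)F)[C@H]3O[C@@H]2C/C(C)=C\CC[C@]3(C)O | intermediate
39 | CNP0209450.4 | CCCC(=O)O[C@H]1[C@@H]2[C@@H]3[C@@H](C[C@H]1C)[C@@H](C)CO[C@@]1(C)CC/C=C(/C)C[C@H]2O[C@H]31 | target

Total step count: 19. Longest linear sequence: 15 steps (steps 5–19, from 8); fragment 1 (steps 1–4) enters at step 10.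

The three steps most likely to fail

Step 9. The facial selectivity of the conjugate addition may be poor, because the controlling centres (C12, C11) are remote from C14 on a flexible seven-membered ring. The fallback sets out from 17 and comes back at 20. C14 would be set under ligand control by 1,4-addition of isopropenylboronic acid pinacol ester with [Rh(OH)(cod)]2 and (R)-BINAP in dioxane/H2O at 50 °C, giving (3R,5R,6S)-6-(tert-butyldimethylsilyloxy)-5-methyl-3-(prop-1-en-2-yl)cycloheptan-1-one F1. Kinetic enol silylation of F1 (LiN(i-Pr)2, Me3SiCl, THF, −78 °C, internal quench) is expected on the side remote from the β-silyloxy group and would return 20.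

Step 10. Bond formation between two hindered carbons may stall or reverse, and the syn selectivity may erode, so that C2 epimers are carried forward. The fallback makes the C2 configuration independent of the aldol; it sets out from 25 (taken on as the C2 epimer mixture) and comes back at 27. Dess–Martin oxidation of the C2 hydroxyl should give the 2-diazo-1,3-diketone F2. Irradiation of F2 in wet THF contracts the ring and traps the ketene with water as the γ-keto acid F3 (C9 acid on C10, C2 ketone on C1). Et3SiH with BF3·OEt2 at −78 °C should then reduce the derived cyclic acyloxycarbenium ion at C2 from the convex face and close lactone 27.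

Step 12. The excited diazo ketone may divert to carbene chemistry (O–H insertion by the free hydroxyl, 1,2-hydride shift from C11), or the lactone enol may be protonated from the wrong face.

Further compounds
F1 | step 9 | (3R,5R,6S)-6-(tert-butyldimethylsilyloxy)-5-methyl-3-(prop-1-en-2-yl)cycloheptan-1-one | O=C1C[C@H](O[Si](C)(C)C(C)(C)C)[C@H](C)C[C@@H](C(C)=C)C1
F2 | step 10 | 2-diazo-1,3-diketone from oxidation of the C2 hydroxyl of 25 | O=C1C(=[N+]=[N-])[C@H](O[Si](C)(C)C(C)(C)C)[C@H](C)C[C@@H](C(C)=C)[C@@H]1C(=O)[C@@](C)(O[Si](C)(C)C(C)(C)C)CCC=C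
F3 | step 10 | ring-contracted γ-keto acid (C9 carboxylic acid on C10, C2 ketone on C1) | OC(=O)[C@@H]1[C@H](O[Si](C)(C)C(C)(C)C)[C@H](C)C[C@@H](C(C)=C)[C@@H]1C(=O)[C@@](C)(O[Si](C)(C)C(C)(C)C)CCC=C
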